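The ten-membered carbocycle (C1–C10) is not closed through a carbon–carbon bond. Its exocyclic enol-ether alkene C8=C9, which joins the γ-carbon C8 of the butenolide ring (O–C12–C11=C7–C8) to the allylic ring carbon C9, is traced back to an eleven-membered cyclic sulfone with sulfur bridging C8 and C9. A single Ramberg–Bäcklund operation chlorinates the doubly activated O,S-acetal carbon C8, closes the episulfone, expels SO2 and thereby contracts the thiacycle to the carbocycle while creating the diene. The sulfone derives from a thiol/γ-hydroxybutenolide seco-compound whose C6, C4 and C2 carbinols are set by a catalytic hetero-Diels–Alder reaction, an axial methyl addition and a CBS reduction.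

Key step: step 18

Numbering: C1 (ring CH next to C2), C2 (OAc), C3, C4 (C(OH)CH3), C5, C6 (O-methacryloyl), C7 and C8 (ring-fusion carbons, C8 on the lactone oxygen), C9 (ylidene CH), C10 (methyl-bearing alkene carbon), C11 (lactone α-carbon), C12 (C=O), C13 (CH2OH). The target is (2S,4S,6R), C1=C10 Z, C8=C9 with C10 trans to the lactone oxygen.

Abbreviations: TBDPS = tert-butyldiphenylsilyl, TES = triethylsilyl, TBS = tert-butyldimethylsilyl.

Remark on the chemistry: the C4 oxygen is silylated from the moment it is created until after the key step, because a free C4–OH lies 1,5 to C8 and would close a six-membered acetal there (or displace the C8 chloride) in preference to the eleven-membered thioacetal.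

Assumption: the catalyst antipodes named in steps 5 and 11 are those expected from the usual face-selectivity models (Re-face attack at C6, 2S carbinol); the mirror-image catalyst would be used if a pilot run showed the opposite sense.

Step 1
Reactants: 1 3,4-bis(hydroxymethyl)furan
Product: 2 [4-(TBDPS-oxymethyl)furan-3-yl]methanol
Conditions: NaH (1.0 equiv), THF, 0 °C to rt; TBDPSCl (1.0 equiv)
Reagents that add atoms: tert-butyl(chloro)diphenylsilane, CC(C)(C)[Si](Cl)(c1ccccc1)c1ccccc1
Why: O-silylation of a symmetrical diol through its monosodium alkoxide should stop at the mono-ether, which leaves one hydroxymethyl group for oxidation and puts the most robust silyl group of the route on the future C13 oxygen.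

Step 2
Reactants: 2 [4-(TBDPS-oxymethyl)furan-3-yl]methanol
Product: 3 4-(TBDPS-oxymethyl)furan-3-carbaldehyde
Conditions: MnO2, CH2Cl2, rt
Reagents that add atoms: none
Why: Heterogeneous MnO2 oxidation of an aryl-type (furylic) primary alcohol should stop at the aldehyde and leave the furan and the silyl ether untouched.

Step 3
Reactants: 4 prop-2-yn-1-ol
Product: 6 (Z)-3-iodo-2-methylprop-2-en-1-ol, via alkenylmagnesium alkoxide 5 (not isolated)
Conditions: MeMgBr (2.5 equiv), CuI (10 mol%), THF, −10 °C to rt; then I2, −78 to 0 °C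
Reagents that add atoms: methylmagnesium bromide, C[Mg]Br; iodine, II
Why: Copper-catalysed anti-carbomagnesiation of the propargylic alkoxide puts the methyl group on the proximal alkyne carbon and magnesium on the terminal carbon cis to CH2O (chelate), so iodinolysis with retention should fix the Z geometry of the future C1=C10 alkene.

Step 4
Reactants: 6 (Z)-3-iodo-2-methylprop-2-en-1-ol
Product: 7 (Z)-3-iodo-2-methylprop-2-enyl triethylsilyl ether
Conditions: TESCl, imidazole, CH2Cl2, 0 °C
Reagents that add atoms: chlorotriethylsilane, CC[Si](Cl)(CC)CC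
Why: Standard O-silylation gives a primary allylic TES ether that tolerates iodine–lithium exchange and is the most labile silyl ether of the later intermediates, so the C9 oxygen can be unmasked alone.

Step 5
Reactants: 3 4-(TBDPS-oxymethyl)furan-3-carbaldehyde; 8 (E)-1-methoxy-3-(trimethylsilyloxy)buta-1,3-diene
Product: 10 (R)-2-[4-(TBDPS-oxymethyl)furan-3-yl]-2,3-dihydro-4H-pyran-4-one, via silylated aldol adduct 9 (not isolated)
Conditions: Ti(OiPr)4 (10 mol%), (R)-BINOL (20 mol%), 4 Å MS, Et2O, −20 °C; then TFA, CH2Cl2, 0 °C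
Reagents that add atoms: none
Why: Catalytic enantioselective hetero-Diels–Alder reaction in its stepwise form (Mukaiyama aldol addition of the diene terminus to the titanium-bound aldehyde, then acid-induced cyclisation with loss of methanol), in which the chiral titanium–BINOL complex should direct C5 to the Re face of the aldehyde and so set C6 as R.

Step 6
Reactants: 10 (R)-2-[4-(TBDPS-oxymethyl)furan-3-yl]-2,3-dihydro-4H-pyran-4-one
Product: 12 (2R)-2-[4-(TBDPS-oxymethyl)furan-3-yl]-4-methyl-4-(triethylsilyloxy)-3,4-dihydro-2H-pyran with the silyloxy group cis to the furyl group, via lithium alkoxide 11 (not isolated)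
Conditions: MeLi, Et2O, −78 °C; then 2,6-lutidine, TESOTf, −78 to 0 °C
Reagents that add atoms: methyllithium, [Li]C; triethylsilyl trifluoromethanesulfonate, CC[Si](CC)(CC)OS(=O)(=O)C(F)(F)F
Why: 1,2-Addition of a hard organolithium to the vinylogous ester carbonyl should occur by axial attack on the half-chair that carries the furyl group pseudo-equatorially, so the C4 oxygen ends up equatorial and cis to the furyl group (anti to the C6 oxygen in the open chain, as in the target), and in-flask silylation of the alkoxide blocks the tertiary oxygen for all later steps.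

Step 7
Reactants: 12 (2R)-2-[4-(TBDPS-oxymethyl)furan-3-yl]-4-methyl-4-(triethylsilyloxy)-3,4-dihydro-2H-pyran
Product: 13 (6R)-6-[4-(TBDPS-oxymethyl)furan-3-yl]-4-methyl-4-(triethylsilyloxy)tetrahydropyran-2-ol (lactol; anomeric mixture)
Conditions: Ph3P·HBr (5 mol%), THF/H2O, 0 °C to rt
Reagents that add atoms: water, O
Why: Acid-catalysed hydration of the cyclic enol ether (protonation at C3, capture of the C2 oxocarbenium ion by water) should give the lactol, because the enol ether is far more basic than the furan or the hindered tertiary silyl ether, and the new anomeric centre is removed in the next step.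

Step 8
Reactants: 13 (6R)-6-[4-(TBDPS-oxymethyl)furan-3-yl]-4-methyl-4-(triethylsilyloxy)tetrahydropyran-2-ol
Product: 14 (6R)-6-[4-(TBDPS-oxymethyl)furan-3-yl]-4-methyl-4-(triethylsilyloxy)tetrahydropyran-2-one (δ-lactone; silyloxy cis to furyl)
Conditions: nPr4N[RuO4] (5 mol%), NMO, 4 Å MS, CH2Cl2, rt
Reagents that add atoms: none
Why: Catalytic perruthenate oxidation of a lactol to the lactone under neutral conditions should raise C2 to the carboxyl level without touching the furan or the silyl ethers.

Step 9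
Reactants: 7 (Z)-3-iodo-2-methylprop-2-enyl triethylsilyl ether; 14 (6R)-6-[4-(TBDPS-oxymethyl)furan-3-yl]-4-methyl-4-(triethylsilyloxy)tetrahydropyran-2-one
Product: 16 seco hydroxy enone (C6–OH; C4–OTES; C2 ketone conjugated to the Z C1=C10 alkene; C9–OTES; furan), via alkenyllithium 15 (not isolated)
Conditions: 7, t-BuLi (2.0 equiv), Et2O, −78 °C; then 14, THF, −78 °C; NH4Cl (aq)
Reagents that add atoms: none
Why: Iodine–lithium exchange with retention of alkene geometry, then single nucleophilic addition of the alkenyllithium to the lactone carbonyl (the lithium lactolate persists at −78 °C and blocks a second addition) should give the Z-enone with the C6 hydroxyl released, in equilibrium with its cyclic hemiketal.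

Step 10
Reactants: 16 seco hydroxy enone
Product: 17 C6-O-TES enone (C6–OTES; C4–OTES; C2 ketone; C9–OTES)
Conditions: TESCl, imidazole, DMAP (cat.), DMF, 0 °C to rt
Reagents that add atoms: chlorotriethylsilane, CC[Si](Cl)(CC)CC
Why: O-silylation of the open-chain hydroxy ketone drains the hemiketal equilibrium and puts on C6 the silyl group that is to be removed first after the key step.

Step 11
Reactants: 17 C6-O-TES enone
Product: 18 (2S)-allylic alcohol (C2–OH; C6–OTES; C4–OTES; C9–OTES)
Conditions: (R)-Me-CBS oxazaborolidine (0.3 equiv), catecholborane, toluene, −78 °C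
Reagents that add atoms: none
Why: Corey–Bakshi–Shibata reduction, in which the oxazaborolidine–borane complex binds the ketone with the alkenyl group as the large substituent and delivers hydride to one face under reagent control, should set C2 as S independently of the remote C4 and C6 centres and without 1,4-reduction.

Step 12
Reactants: 18 (2S)-allylic alcohol
Product: 19 C2-O-TBS ether (C2–OTBS; C6–OTES; C4–OTES; C9–OTES)
Conditions: TBSOTf, 2,6-lutidine, CH2Cl2, −78 °C
Reagents that add atoms: tert-butyldimethylsilyl trifluoromethanesulfonate, CC(C)(C)[Si](C)(C)OS(=O)(=O)C(F)(F)F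
Why: O-silylation with the silyl triflate gives C2 a group that is orthogonal in lability to the TES ether at C6 and the TBDPS ether at C13, as the end game requires.

Step 13
Reactants: 19 C2-O-TBS ether
Product: 20 C9 primary allylic alcohol (C9–OH; C2–OTBS; C6–OTES; C4–OTES)
Conditions: PPTS (cat.), MeOH/CH2Cl2, −10 °C
Reagents that add atoms: none
Why: Acid-catalysed methanolysis of silyl ethers discriminates on steric grounds, so the primary allylic TES ether at C9 should be cleaved well before the hindered secondary (C6) and tertiary (C4) TES ethers, the TBS ether and the TBDPS ether.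

Step 14
Reactants: 20 C9 primary allylic alcohol
Product: 21 C9 thioacetate (C9–SAc; furan)
Conditions: PPh3, DIAD, AcSH, THF, 0 °C
Reagents that add atoms: thioacetic acid, CC(=O)S
Why: Mitsunobu thioesterification of a primary allylic alcohol by SN2 displacement of the oxyphosphonium ion introduces sulfur at C9 as a thioester, which is inert to singlet oxygen.

Step 15
Reactants: 21 C9 thioacetate
Product: 23 γ-hydroxybutenolide thioacetate (C12 lactone carbonyl; C8 hemiacetal; C8 epimers), via furan endoperoxide 22 (not isolated)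
Conditions: O2, tetraphenylporphyrin (cat.), iPr2NEt, CH2Cl2, visible light, −78 °C
Reagents that add atoms: dioxygen, O=O
Why: [4+2] Cycloaddition of singlet oxygen to the furan and base-induced Kornblum–DeLaMare-type fragmentation of the endoperoxide, in which the hindered amine should remove the more accessible bridgehead hydrogen at C12 (next to CH2OSi) and not the one at C8 (next to the branched C6 carbinol), make C12 the lactone carbonyl and C8 the hemiacetal carbon; the furan reacts far faster than the deactivated trisubstituted alkene and the C8 configuration is inconsequential.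

Step 16
Reactants: 23 γ-hydroxybutenolide thioacetate
Product: 25 eleven-membered cyclic S,O-acetal (sulfur bridging C8 and C9; C8 epimers), via free thiol 24 (not isolated)
Conditions: NaSMe (2.1 equiv), MeOH, −20 °C; AcOH; then CSA (cat.), 4 Å MS, CH2Cl2 (0.002 M), rt
Reagents that add atoms: none
Why: Transthioesterification with thiomethoxide frees the C9 thiol, and acid-catalysed thioacetalisation of the pseudo-acid (through the acyloxocarbenium ion at C8) under high dilution should close the eleven-membered ring by carbon–sulfur bond formation, since the silylated C4 oxygen cannot compete and either C8 epimer is acceptable.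

Step 17
Reactants: 25 eleven-membered cyclic S,O-acetal
Product: 26 eleven-membered cyclic sulfone (C6–OTES; C4–OTES; C2–OTBS; C13–OTBDPS; C8 epimers)
Conditions: (NH4)6Mo7O24·4H2O (cat.), H2O2 (30%), EtOH, 0 °C to rt
Reagents that add atoms: hydrogen peroxide, OO
Why: Molybdate-catalysed peroxide oxidation should take the sulfide through the sulfoxide to the sulfone without epoxidation, because the alkenes are electron-poor (butenolide) or deactivated by allylic oxygen and sulfur substituents.

Step 18
Reactants: 26 eleven-membered cyclic sulfone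
Product: 29 tetrasilylated bicyclic dienyl lactone (ten-membered carbocycle fused to the ylidene-butenolide; C6–OTES; C4–OTES; C2–OTBS; C13–OTBDPS), via C8-chlorosulfone 27 (not isolated), via episulfone 28 (not isolated)
Conditions: KOtBu (1.05 equiv), THF, −78 °C; C2Cl6 (1.1 equiv); then KOtBu (2.5 equiv), −78 to 0 °C
Reagents that add atoms: none
Why: Ramberg–Bäcklund reaction: the first equivalent of base removes the C8 hydrogen, which is α to the sulfone and γ in the butenolide (aromatic 2-oxidofuran anion), C2Cl6 transfers positive chlorine to that carbon, further base deprotonates allylic C9, 3-exo-tet displacement of chloride forms the episulfone, and cheletropic loss of SO2 gives C8=C9. The closest precedents are the conversion of anomeric (O,S-acetal) sulfones into exocyclic enol ethers and the Ramberg–Bäcklund contraction of cyclic sulfones to medium-ring alkenes and dienes. The ten-membered carbocycle arises by contraction of the eleven-membered thiacycle (C8–C9 bond formation inside an existing ring) and not by an end-to-end cyclisation, and the only ring actually closed is the transient three-membered episulfone. No stereocentre is created and the C8 configuration of 26 is erased. Two selectivities are needed: site selectivity (only C8, then C9, may be deprotonated), secured by the large acidity gap and by silylation of every oxygen so that no alkoxide can attack C8 or the lactone, and alkene geometry (C10 trans to the lactone oxygen, cis within the ring), expected because C9 of the episulfone can equilibrate and the ring already bent by the Z C1=C10 alkene should accommodate only the cis-fused episulfone. Portionwise base at low temperature should limit epimerisation at C6 and vinylogous loss of silanolate.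

Step 19
Reactants: 29 tetrasilylated bicyclic dienyl lactone
Product: 30 C6 alcohol (C6–OH; C4–OTES; C2–OTBS; C13–OTBDPS)
Conditions: HF·pyridine, pyridine, THF, 0 °C
Reagents that add atoms: none
Why: Buffered fluoride-mediated desilylation should cleave the secondary TES ether at C6 selectively, since the tertiary TES, secondary TBS and primary TBDPS ethers react markedly more slowly and the non-basic medium spares the dienyl enol lactone.

Step 20
Reactants: 30 C6 alcohol
Product: 31 C6 methacrylate (C4–OTES; C2–OTBS; C13–OTBDPS)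
Conditions: methacrylic anhydride, Et3N, DMAP (cat.), CH2Cl2, 0 °C to rt
Reagents that add atoms: methacrylic anhydride, C=C(C)C(=O)OC(=O)C(C)=C
Why: DMAP-catalysed acylation (nucleophilic catalysis) of the only free hydroxyl installs the methacrylate at C6.

Step 21
Reactants: 31 C6 methacrylate
Product: 32 C2,C4-diol (C6 methacrylate; C13–OTBDPS)
Conditions: HF·pyridine, THF, 0 °C to rt
Reagents that add atoms: none
Why: Unbuffered acidic fluoride should remove the allylic secondary TBS ether at C2 and the tertiary TES ether at C4, while the primary TBDPS ether, the slowest silyl ether toward acidic fluoride, is kept so that the C13 oxygen stays masked during acetylation.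

Step 22
Reactants: 32 C2,C4-diol
Product: 33 C2 acetate (C6 methacrylate; C4–OH; C13–OTBDPS)
Conditions: Ac2O, pyridine, DMAP (cat.), CH2Cl2, 0 °C
Reagents that add atoms: acetic anhydride, CC(=O)OC(C)=O
Why: Acylation discriminates by substitution, so the secondary allylic C2 hydroxyl should be acetylated while the tertiary C4 hydroxyl stays free under these mild conditions.

Step 23
Reactants: 33 C2 acetate
Product: 34 CNP0246543.1 (target)
Conditions: HF·pyridine (excess), THF, rt, prolonged
Reagents that add atoms: none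
Why: Prolonged fluoride-mediated desilylation cleaves the primary TBDPS ether, and the non-basic conditions should avoid ester cleavage and acyl migration to the liberated C13 hydroxyl.

Compound list

1 | 3,4-bis(hydroxymethyl)furan | OCc1cocc1CO | starting material
2 | [4-(TBDPS-oxymethyl)furan-3-yl]methanol | OCc1cocc1CO[Si](c2ccccc2)(c2ccccc2)C(C)(C)C | intermediate
3 | 4-(TBDPS-oxymethyl)furan-3-carbaldehyde | O=Cc1cocc1CO[Si](c2ccccc2)(c2ccccc2)C(C)(C)C | intermediate
4 | prop-2-yn-1-ol | C#CCO | starting material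
5 | bromomagnesium (Z)-3-(bromomagnesio)-2-methylprop-2-en-1-olate (not isolated) | Br[Mg]OC/C(C)=C\[Mg]Br | intermediate
6 | (Z)-3-iodo-2-methylprop-2-en-1-ol | OC/C(C)=C\I | intermediate
7 | (Z)-3-iodo-2-methylprop-2-enyl triethylsilyl ether | CC[Si](CC)(CC)OC/C(C)=C\I | intermediate
8 | (E)-1-methoxy-3-(trimethylsilyloxy)buta-1,3-diene | CO/C=C/C(=C)O[Si](C)(C)C | starting material
9 | (1E,5R)-1-methoxy-5-[4-(TBDPS-oxymethyl)furan-3-yl]-5-(trimethylsilyloxy)pent-1-en-3-one (not isolated) | CO/C=C/C(=O)C[C@@H](O[Si](C)(C)C)c1cocc1CO[Si](c2ccccc2)(c2ccccc2)C(C)(C)C | intermediate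
10 | (R)-2-[4-(TBDPS-oxymethyl)furan-3-yl]-2,3-dihydro-4H-pyran-4-one | O=C1C=CO[C@@H](c2cocc2CO[Si](c3ccccc3)(c3ccccc3)C(C)(C)C)C1 | intermediate
11 | lithium (2R)-2-[4-(TBDPS-oxymethyl)furan-3-yl]-4-methyl-3,4-dihydro-2H-pyran-4-olate, oxygen cis to furyl (not isolated) | [Li+].[O-][C@@]1(C)C=CO[C@@H](c2cocc2CO[Si](c3ccccc3)(c3ccccc3)C(C)(C)C)C1 | intermediate
12 | (2R)-2-[4-(TBDPS-oxymethyl)furan-3-yl]-4-methyl-4-(triethylsilyloxy)-3,4-dihydro-2H-pyran, silyloxy cis to furyl | CC[Si](CC)(CC)O[C@@]1(C)C=CO[C@@H](c2cocc2CO[Si](c3ccccc3)(c3ccccc3)C(C)(C)C)C1 | intermediate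
13 | (6R)-6-[4-(TBDPS-oxymethyl)furan-3-yl]-4-methyl-4-(triethylsilyloxy)tetrahydropyran-2-ol, silyloxy cis to furyl, anomeric mixture | OC1O[C@@H](c2cocc2CO[Si](c3ccccc3)(c3ccccc3)C(C)(C)C)C[C@@](C)(O[Si](CC)(CC)CC)C1 | intermediate
14 | (6R)-6-[4-(TBDPS-oxymethyl)furan-3-yl]-4-methyl-4-(triethylsilyloxy)tetrahydropyran-2-one, silyloxy cis to furyl | O=C1O[C@@H](c2cocc2CO[Si](c3ccccc3)(c3ccccc3)C(C)(C)C)C[C@@](C)(O[Si](CC)(CC)CC)C1 | intermediate
15 | (Z)-[2-methyl-3-(triethylsilyloxy)prop-1-enyl]lithium (not isolated) | CC[Si](CC)(CC)OC/C(C)=C\[Li] | intermediate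
16 | seco hydroxy enone: (6R)-C6–OH, C4–OTES, C2 ketone, Z C1=C10, C9–OTES, furan with C13–OTBDPS | O[C@@H](c1cocc1CO[Si](c2ccccc2)(c2ccccc2)C(C)(C)C)C[C@@](C)(O[Si](CC)(CC)CC)CC(=O)/C=C(C)\CO[Si](CC)(CC)CC | intermediate
17 | C6-O-TES enone: C6–OTES, C4–OTES, C2 ketone, C9–OTES | CC[Si](CC)(CC)O[C@@H](c1cocc1CO[Si](c2ccccc2)(c2ccccc2)C(C)(C)C)C[C@@](C)(O[Si](CC)(CC)CC)CC(=O)/C=C(C)\CO[Si](CC)(CC)CC | intermediate
18 | (2S)-allylic alcohol: C2–OH, C6–OTES, C4–OTES, C9–OTES | CC[Si](CC)(CC)O[C@@H](c1cocc1CO[Si](c2ccccc2)(c2ccccc2)C(C)(C)C)C[C@@](C)(O[Si](CC)(CC)CC)C[C@H](O)/C=C(C)\CO[Si](CC)(CC)CC | intermediate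
19 | C2-O-TBS ether: C2–OTBS, C6–OTES, C4–OTES, C9–OTES | CC[Si](CC)(CC)O[C@@H](c1cocc1CO[Si](c2ccccc2)(c2ccccc2)C(C)(C)C)C[C@@](C)(O[Si](CC)(CC)CC)C[C@H](O[Si](C)(C)C(C)(C)C)/C=C(C)\CO[Si](CC)(CC)CC | intermediate
20 | C9 primary allylic alcohol: C9–OH, C2–OTBS, C6–OTES, C4–OTES | CC[Si](CC)(CC)O[C@@H](c1cocc1CO[Si](c2ccccc2)(c2ccccc2)C(C)(C)C)C[C@@](C)(O[Si](CC)(CC)CC)C[C@H](O[Si](C)(C)C(C)(C)C)/C=C(C)\CO | intermediate
21 | C9 thioacetate: C9–SAc, furan intact | CC[Si](CC)(CC)O[C@@H](c1cocc1CO[Si](c2ccccc2)(c2ccccc2)C(C)(C)C)C[C@@](C)(O[Si](CC)(CC)CC)C[C@H](O[Si](C)(C)C(C)(C)C)/C=C(C)\CSC(C)=O | intermediate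
22 | furan endoperoxide (2,3,7-trioxabicyclo[2.2.1]hept-5-ene spanning C8 and C12; not isolated) | C12OOC(O1)C(CO[Si](c3ccccc3)(c3ccccc3)C(C)(C)C)=C2[C@H](O[Si](CC)(CC)CC)C[C@@](C)(O[Si](CC)(CC)CC)C[C@H](O[Si](C)(C)C(C)(C)C)/C=C(C)\CSC(C)=O | intermediate
23 | γ-hydroxybutenolide thioacetate: C12 lactone carbonyl, C8–OH (epimers), C9–SAc | O=C1OC(O)C(=C1CO[Si](c2ccccc2)(c2ccccc2)C(C)(C)C)[C@H](O[Si](CC)(CC)CC)C[C@@](C)(O[Si](CC)(CC)CC)C[C@H](O[Si](C)(C)C(C)(C)C)/C=C(C)\CSC(C)=O | intermediate
24 | γ-hydroxybutenolide thiol: C8–OH, C9–SH (not isolated) | O=C1OC(O)C(=C1CO[Si](c2ccccc2)(c2ccccc2)C(C)(C)C)[C@H](O[Si](CC)(CC)CC)C[C@@](C)(O[Si](CC)(CC)CC)C[C@H](O[Si](C)(C)C(C)(C)C)/C=C(C)\CS | intermediate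
25 | eleven-membered cyclic S,O-acetal: sulfur bridging C8 and C9, C8 epimers | O=C1OC2C(=C1CO[Si](c3ccccc3)(c3ccccc3)C(C)(C)C)[C@H](O[Si](CC)(CC)CC)C[C@@](C)(O[Si](CC)(CC)CC)C[C@H](O[Si](C)(C)C(C)(C)C)/C=C(C)\CS2 | intermediate
26 | eleven-membered cyclic sulfone (key-step precursor): C6–OTES, C4–OTES, C2–OTBS, C13–OTBDPS, C8 epimers | O=C1OC2C(=C1CO[Si](c3ccccc3)(c3ccccc3)C(C)(C)C)[C@H](O[Si](CC)(CC)CC)C[C@@](C)(O[Si](CC)(CC)CC)C[C@H](O[Si](C)(C)C(C)(C)C)/C=C(C)\CS2(=O)=O | intermediate
27 | C8-chloro cyclic sulfone (not isolated) | O=C1OC2(Cl)C(=C1CO[Si](c3ccccc3)(c3ccccc3)C(C)(C)C)[C@H](O[Si](CC)(CC)CC)C[C@@](C)(O[Si](CC)(CC)CC)C[C@H](O[Si](C)(C)C(C)(C)C)/C=C(C)\CS2(=O)=O | intermediate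
28 | episulfone (thiirane 1,1-dioxide spanning C8 and C9; not isolated) | O=C1OC23C(=C1CO[Si](c4ccccc4)(c4ccccc4)C(C)(C)C)[C@H](O[Si](CC)(CC)CC)C[C@@](C)(O[Si](CC)(CC)CC)C[C@H](O[Si](C)(C)C(C)(C)C)/C=C(C)\C2S3(=O)=O | intermediate
29 | tetrasilylated bicyclic dienyl lactone (key-step product): C6–OTES, C4–OTES, C2–OTBS, C13–OTBDPS | CC[Si](CC)(CC)O[C@@H]1C[C@@](C)(O[Si](CC)(CC)CC)C[C@H](O[Si](C)(C)C(C)(C)C)/C=C(C)\C=C2\OC(=O)C(CO[Si](c3ccccc3)(c3ccccc3)C(C)(C)C)=C21 | intermediate
30 | C6 alcohol: C6–OH, C4–OTES, C2–OTBS, C13–OTBDPS | O[C@@H]1C[C@@](C)(O[Si](CC)(CC)CC)C[C@H](O[Si](C)(C)C(C)(C)C)/C=C(C)\C=C2\OC(=O)C(CO[Si](c3ccccc3)(c3ccccc3)C(C)(C)C)=C21 | intermediate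
31 | C6 methacrylate: C4–OTES, C2–OTBS, C13–OTBDPS | C=C(C)C(=O)O[C@@H]1C[C@@](C)(O[Si](CC)(CC)CC)C[C@H](O[Si](C)(C)C(C)(C)C)/C=C(C)\C=C2\OC(=O)C(CO[Si](c3ccccc3)(c3ccccc3)C(C)(C)C)=C21 | intermediate
32 | C2,C4-diol: C6 methacrylate, C13–OTBDPS | C=C(C)C(=O)O[C@@H]1C[C@@](C)(O)C[C@H](O)/C=C(C)\C=C2\OC(=O)C(CO[Si](c3ccccc3)(c3ccccc3)C(C)(C)C)=C21 | intermediate
33 | C2 acetate: C6 methacrylate, C4–OH, C13–OTBDPS | C=C(C)C(=O)O[C@@H]1C[C@@](C)(O)C[C@H](OC(C)=O)/C=C(C)\C=C2\OC(=O)C(CO[Si](c3ccccc3)(c3ccccc3)C(C)(C)C)=C21 | intermediate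
34 | CNP0246543.1 | C=C(C)C(=O)O[C@@H]1C[C@@](C)(O)C[C@H](OC(C)=O)/C=C(C)\C=C2\OC(=O)C(CO)=C21 | target

Total step count: 23. Longest linear sequence: 21 steps (steps 1, 2 and 5–23, from compound 1); steps 3 and 4 prepare the alkenyl iodide 7.

Steps most likely to fail

Step 18 (ring contraction). Possible failures are chlorination at C11 or C9 instead of C8, vinylogous loss of silanolate from the C8 or C9 carbanions, epimerisation at C6 by excess base, or extrusion through a trans-fused episulfone that gives the wrong C8=C9 geometry. The fallback gives up the sulfur tether and closes C8=C9 by Wittig olefination, a known route to ylidene-butenolides and ylidene-phthalides from pseudo-acid-derived phosphonium salts. It sets out from alcohol 20. MnO2 in CH2Cl2 should oxidise the C9 allylic alcohol to the (Z)-enal F1. Photooxygenation as in step 15 should pass through the furan endoperoxide F2 and give the γ-hydroxybutenolide enal F3. Ph3P·HBr in MeCN over 4 Å MS should replace the C8 hydroxyl by phosphorus and give the C8 triphenylphosphonium bromide F4. Slow addition of F4 to Et3N in CH2Cl2 at high dilution should generate the stabilised C8 ylide F5, which condenses with the C9 aldehyde in an intramolecular Wittig reaction and returns to the route at 29.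

Step 16 (eleven-membered thioacetal). Possible failures are oligomerisation under the reversible acid conditions, ring-opening or conjugate addition at the pseudo-acid during the basic S-deacetylation, and loss of the C6 TES ether. The fallback replaces the equilibrium dehydration by a kinetically controlled, glycosylation-type substitution on a stable pseudo-ester with a separately purified thiol. It sets out from 23. PPTS in MeOH should convert the hemiacetal into the base-stable γ-methoxybutenolide thioacetate F6. K2CO3 in degassed MeOH at 0 °C should then free the thiol and give the γ-methoxybutenolide thiol F7. Syringe-pump addition of F7 to TMSOTf and 2,6-di-tert-butyl-4-methylpyridine in CH2Cl2 at −78 °C should ionise the methoxy group to the acyloxocarbenium ion at C8, which the thiol captures irreversibly, returning to the route at 25.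

Step 15 (furan oxygenation). Possible failures are removal of the C8 instead of the C12 bridgehead hydrogen during endoperoxide fragmentation (lactone carbonyl on the wrong carbon), or a competing ene reaction at C1=C10. The fallback fixes the carbonyl position before any oxygen is delivered to C8. It sets out from 19. Iridium-catalysed C–H borylation ([Ir(OMe)(cod)]2, 4,4'-di-tert-butyl-2,2'-bipyridine, B2pin2, hexane) should functionalise the less hindered furan α-carbon C12 and give the C12 pinacol boronate F8. NaBO3·4H2O in THF/H2O should oxidise the boronate to the 2-hydroxyfuran, which tautomerises to the butenolide F9 (C12 carbonyl, C8 methylene). PPTS in MeOH as in step 13 should give the butenolide C9 alcohol F10, and the Mitsunobu reaction of step 14 the butenolide thioacetate F11. TIPSOTf and Et3N in CH2Cl2 should convert the butenolide into the 2-(triisopropylsilyloxy)furan F12. Singlet oxygen at −78 °C without base should then give the silyl (Z)-4-oxo-enoate F13, which loses the silyl group on aqueous work-up and closes to the γ-hydroxybutenolide, returning to the route at 23.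

Further compounds

F1 | step 18 | (Z)-enal: C9 aldehyde, C2–OTBS, C6–OTES, C4–OTES, furan | CC[Si](CC)(CC)O[C@@H](c1cocc1CO[Si](c2ccccc2)(c2ccccc2)C(C)(C)C)C[C@@](C)(O[Si](CC)(CC)CC)C[C@H](O[Si](C)(C)C(C)(C)C)/C=C(C)\C=O
F2 | step 18 | furan endoperoxide of the enal (not isolated) | C12OOC(O1)C(CO[Si](c3ccccc3)(c3ccccc3)C(C)(C)C)=C2[C@H](O[Si](CC)(CC)CC)C[C@@](C)(O[Si](CC)(CC)CC)C[C@H](O[Si](C)(C)C(C)(C)C)/C=C(C)\C=O
F3 | step 18 | γ-hydroxybutenolide enal: C8–OH, C9 aldehyde | O=C1OC(O)C(=C1CO[Si](c2ccccc2)(c2ccccc2)C(C)(C)C)[C@H](O[Si](CC)(CC)CC)C[C@@](C)(O[Si](CC)(CC)CC)C[C@H](O[Si](C)(C)C(C)(C)C)/C=C(C)\C=O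
F4 | step 18 | C8 triphenylphosphonium bromide of the butenolide enal | O=C1OC([P+](c2ccccc2)(c2ccccc2)c2ccccc2)C(=C1CO[Si](c2ccccc2)(c2ccccc2)C(C)(C)C)[C@H](O[Si](CC)(CC)CC)C[C@@](C)(O[Si](CC)(CC)CC)C[C@H](O[Si](C)(C)C(C)(C)C)/C=C(C)\C=O.[Br-]
F5 | step 18 | C8 phosphorus ylide (not isolated) | O=C1OC(=P(c2ccccc2)(c2ccccc2)c2ccccc2)C(=C1CO[Si](c2ccccc2)(c2ccccc2)C(C)(C)C)[C@H](O[Si](CC)(CC)CC)C[C@@](C)(O[Si](CC)(CC)CC)C[C@H](O[Si](C)(C)C(C)(C)C)/C=C(C)\C=O
F6 | step 16 | γ-methoxybutenolide thioacetate: C8–OMe, C9–SAc | O=C1OC(OC)C(=C1CO[Si](c2ccccc2)(c2ccccc2)C(C)(C)C)[C@H](O[Si](CC)(CC)CC)C[C@@](C)(O[Si](CC)(CC)CC)C[C@H](O[Si](C)(C)C(C)(C)C)/C=C(C)\CSC(C)=O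
F7 | step 16 | γ-methoxybutenolide thiol: C8–OMe, C9–SH | O=C1OC(OC)C(=C1CO[Si](c2ccccc2)(c2ccccc2)C(C)(C)C)[C@H](O[Si](CC)(CC)CC)C[C@@](C)(O[Si](CC)(CC)CC)C[C@H](O[Si](C)(C)C(C)(C)C)/C=C(C)\CS
F8 | step 15 | C12 pinacol boronate of furan 19 | CC[Si](CC)(CC)O[C@@H](c1coc(B2OC(C)(C)C(C)(C)O2)c1CO[Si](c3ccccc3)(c3ccccc3)C(C)(C)C)C[C@@](C)(O[Si](CC)(CC)CC)C[C@H](O[Si](C)(C)C(C)(C)C)/C=C(C)\CO[Si](CC)(CC)CC
F9 | step 15 | butenolide: C12 carbonyl, C8 methylene, C9–OTES | O=C1OCC(=C1CO[Si](c2ccccc2)(c2ccccc2)C(C)(C)C)[C@H](O[Si](CC)(CC)CC)C[C@@](C)(O[Si](CC)(CC)CC)C[C@H](O[Si](C)(C)C(C)(C)C)/C=C(C)\CO[Si](CC)(CC)CC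
F10 | step 15 | butenolide C9 alcohol | O=C1OCC(=C1CO[Si](c2ccccc2)(c2ccccc2)C(C)(C)C)[C@H](O[Si](CC)(CC)CC)C[C@@](C)(O[Si](CC)(CC)CC)C[C@H](O[Si](C)(C)C(C)(C)C)/C=C(C)\CO
F11 | step 15 | butenolide C9 thioacetate | O=C1OCC(=C1CO[Si](c2ccccc2)(c2ccccc2)C(C)(C)C)[C@H](O[Si](CC)(CC)CC)C[C@@](C)(O[Si](CC)(CC)CC)C[C@H](O[Si](C)(C)C(C)(C)C)/C=C(C)\CSC(C)=O
F12 | step 15 | 2-(triisopropylsilyloxy)furan: silyloxy on C12, C9–SAc | CC(C)[Si](Oc1occ(c1CO[Si](c2ccccc2)(c2ccccc2)C(C)(C)C)[C@H](O[Si](CC)(CC)CC)C[C@@](C)(O[Si](CC)(CC)CC)C[C@H](O[Si](C)(C)C(C)(C)C)/C=C(C)\CSC(C)=O)(C(C)C)C(C)C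
F13 | step 15 | triisopropylsilyl (Z)-4-oxo-enoate: C8 aldehyde, C12 silyl ester (not isolated) | O=C/C(=C(/CO[Si](c2ccccc2)(c2ccccc2)C(C)(C)C)C(=O)O[Si](C(C)C)(C(C)C)C(C)C)[C@H](O[Si](CC)(CC)CC)C[C@@](C)(O[Si](CC)(CC)CC)C[C@H](O[Si](C)(C)C(C)(C)C)/C=C(C)\CSC(C)=O
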